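**Retrosynthetic overview**
1. Target 12 ⇒ aryl bromide 10 + acrylic acid (Heck disconnection of the C5–vinyl bond).
2. 10 ⇒ trans ester 9 (one hydride operation turns the ester into CH2OH and frees the phenol).
3. 9 ⇒ benzofuran-3-carboxylate 5 + aryl boronate 8, by an enantioselective Rh-catalysed conjugate arylation that dearomatises the furan ring (forms C2–aryl and sets C2; C3 is then set trans by epimerisation).
4. 5 ⇒ o-vanillin (1): bromination, then furan annulation with ethyl diazoacetate.
5. Ring order: both benzene rings are bought; the furan ring is built aromatic (Step 2) and then dearomatised (Step 4).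

Assumption: the SMILES is read as the (2R,3S)-trans dihydrobenzofuran with an E acrylic acid; boronate 6 and ethyl diazoacetate are taken as catalogue reagents.

**Step 1**
Reactants: 1 o-vanillin (2-hydroxy-3-methoxybenzaldehyde); 2 bromine
Product: 3 5-bromo-2-hydroxy-3-methoxybenzaldehyde
Conditions: Br2 (1.05 equiv), NaOAc, AcOH, rt
Reagents that add atoms: bromine, BrBr
Why: Electrophilic aromatic bromination; the free OH directs para (both ortho positions are blocked), giving the bromide that becomes C5 of the benzofuran.

**Step 2**
Reactants: 3; 4 ethyl diazoacetate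
Product: 5 ethyl 5-bromo-7-methoxy-1-benzofuran-3-carboxylate
Conditions: HBF4·OEt2 (10 mol %), CH2Cl2, rt; then conc. H2SO4, rt
Reagents that add atoms: ethyl diazoacetate, CCOC(=O)C=[N+]=[N-]
Why: Acid-catalysed addition of the diazo ester to the aldehyde with 1,2-aryl shift (Roskamp-type salicylaldehyde-to-benzofuran-3-carboxylate annulation) gives the α-formyl arylacetate, which closes to the lactol and dehydrates to the furan; no stereocentre is formed.

**Step 3**
Reactants: 6 2-methoxy-4-(4,4,5,5-tetramethyl-1,3,2-dioxaborolan-2-yl)phenol; 7 pivaloyl chloride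
Product: 8 2-methoxy-4-(4,4,5,5-tetramethyl-1,3,2-dioxaborolan-2-yl)phenyl pivalate
Conditions: PivCl (1.2 equiv), Et3N, DMAP (5 mol %), CH2Cl2, 0 °C → rt
Reagents that add atoms: pivaloyl chloride, CC(C)(C)C(=O)Cl
Why: Simple O-acylation; the pivalate survives the weakly basic Rh step and DBU, keeps the phenol from ionising, and is removed without an extra step by the hydride in Step 5.

**Step 4 (key step)**
Reactants: 5; 8 (3 equiv)
Product: 9 ethyl (2R,3R)-5-bromo-7-methoxy-2-[3-methoxy-4-(pivaloyloxy)phenyl]-2,3-dihydro-1-benzofuran-3-carboxylate (2,3-trans)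
Conditions: [RhCl(C2H4)2]2 (2.5 mol %), (S,S)-Ph-bod* [(1S,4S)-2,5-diphenylbicyclo[2.2.2]octa-2,5-diene] (5.5 mol %), aq KOH (15 mol %), dioxane/H2O 10:1, 60–80 °C; then crude + DBU (1 equiv), PhMe, 50 °C
Reagents that add atoms: boronate 8 (transfers the aryl group), COc1cc(B2OC(C)(C)C(C)(C)O2)ccc1OC(=O)C(C)(C)C
Why: Proposed new method: asymmetric dearomative Hayashi–Miyaura 1,4-arylation. Aryl–Rh(I) (from B→Rh transmetalation) adds syn across the enol-ether-like C2=C3 bond of the weakly aromatic furan ring, aryl to C2 (β to the ester) and Rh to C3 as an oxa-π-allyl enolate that water protonates, with the chiral diene choosing the C2 face. The (S,S) ligand is predicted by the Hayashi αsi-face model to give 2R; this must be confirmed on the first run, and the (R,R) ligand used if the sense is reversed. DBU then equilibrates only C3 to the more stable trans ester, because C2 is locked: the pivalate blocks p-quinone-methide ionisation, and retro-oxa-Michael opening is a reverse 5-endo-trig process. The closest known reactions are Rh/chiral-diene or bisphosphine 1,4-arylations of chromones, coumarins and 4-quinolones.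

**Step 5**
Reactants: 9
Product: 10 [(2R,3S)-5-bromo-2-(4-hydroxy-3-methoxyphenyl)-7-methoxy-2,3-dihydro-1-benzofuran-3-yl]methanol
Conditions: DIBAL-H (6 equiv), PhMe/THF, −40 → 0 °C; Rochelle salt work-up
Reagents that add atoms: none
Why: Hydride reduction of the ethyl ester to the primary alcohol with concurrent reductive cleavage of the aryl pivalate, under non-basic conditions that do not enolise C3. The same geometry is now named 3S because CH2OH ranks below C2, and C3 is no longer epimerisable.

**Step 6**
Reactants: 10; 11 acrylic acid (3 equiv)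
Product: 12 (E)-3-[(2R,3S)-2-(4-hydroxy-3-methoxyphenyl)-3-(hydroxymethyl)-7-methoxy-2,3-dihydro-1-benzofuran-5-yl]prop-2-enoic acid (target)
Conditions: Pd(OAc)2 (5 mol %), P(o-tol)3 (12 mol %), Et3N (4 equiv), DMF, 100 °C; acidify to pH 3
Reagents that add atoms: acrylic acid, C=CC(=O)O
Why: Mizoroki–Heck reaction (syn insertion, syn β-H elimination) gives the E cinnamic acid directly and tolerates free phenols and alcohols. The sp3 centres are untouched, and any reversible quinone-methide opening at C2 returns to trans because C3 is fixed.

**Compound list**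
1 | o-vanillin (2-hydroxy-3-methoxybenzaldehyde) | COc1cccc(C=O)c1O | starting material
2 | bromine | BrBr | starting material
3 | 5-bromo-2-hydroxy-3-methoxybenzaldehyde | COc1cc(Br)cc(C=O)c1O | intermediate
4 | ethyl diazoacetate | CCOC(=O)C=[N+]=[N-] | starting material
5 | ethyl 5-bromo-7-methoxy-1-benzofuran-3-carboxylate | CCOC(=O)c1coc2c(OC)cc(Br)cc12 | intermediate
6 | 2-methoxy-4-(4,4,5,5-tetramethyl-1,3,2-dioxaborolan-2-yl)phenol | COc1cc(B2OC(C)(C)C(C)(C)O2)ccc1O | starting material
7 | pivaloyl chloride | CC(C)(C)C(=O)Cl | starting material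
8 | 2-methoxy-4-(4,4,5,5-tetramethyl-1,3,2-dioxaborolan-2-yl)phenyl pivalate | COc1cc(B2OC(C)(C)C(C)(C)O2)ccc1OC(=O)C(C)(C)C | intermediate
9 | ethyl (2R,3R)-5-bromo-7-methoxy-2-[3-methoxy-4-(pivaloyloxy)phenyl]-2,3-dihydro-1-benzofuran-3-carboxylate | COc1cc([C@@H]2Oc3c(OC)cc(Br)cc3[C@H]2C(=O)OCC)ccc1OC(=O)C(C)(C)C | intermediate
10 | [(2R,3S)-5-bromo-2-(4-hydroxy-3-methoxyphenyl)-7-methoxy-2,3-dihydro-1-benzofuran-3-yl]methanol | COc1cc([C@@H]2Oc3c(OC)cc(Br)cc3[C@H]2CO)ccc1O | intermediate
11 | acrylic acid | C=CC(=O)O | starting material
12 | (E)-3-[(2R,3S)-2-(4-hydroxy-3-methoxyphenyl)-3-(hydroxymethyl)-7-methoxy-2,3-dihydro-1-benzofuran-5-yl]prop-2-enoic acid | COc1cc([C@@H]2Oc3c(OC)cc(/C=C/C(=O)O)cc3[C@H]2CO)ccc1O | target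

**Totals**
Total steps: 6. Longest linear sequence: 5 (1 → 3 → 5 → 9 → 10 → 12). Compound 3 is itself a catalogue item; buying it removes Step 1.

**Three steps most likely to fail**
1. Step 4. The furan C2=C3 bond may be too poor an acceptor, the Rh enolate may rearomatise by β-H elimination to the 2-arylbenzofuran, and the ee and facial sense are unproven. Fallback: split the event into Pd-catalysed C2–H arylation of 5 with 4-iodo-2-methoxyphenyl pivalate to give the aromatic 2-arylbenzofuran-3-carboxylate, then enantioselective hydrogenation of the furan ring (Ru–NHC or Ir–N,P catalyst, cis product) and the same DBU epimerisation at C3.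
2. Step 6. The bromide is electron-rich, and at 100 °C the free phenol can open the ring through the quinone methide (stilbene formation, loss of CH2O). Fallback: replace the Heck reaction by formylation and condensation: bis-TBS protect 10, Br/Li exchange then DMF to the 5-carbaldehyde, Knoevenagel–Doebner with malonic acid (pyridine/piperidine), then TBAF.
3. Step 5. Partial reduction to the epimerisable α-aryl aldehyde, or reductive ring opening via the quinone methide once the pivalate is cleaved, would erode dr or yield. Fallback: change the protecting-group logic: carry the phenol as a TIPS ether (6 + TIPSCl), reduce the ester with LiBH4, and unveil the phenol in a separate buffered TBAF/AcOH step after the Heck reaction (one extra step).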